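Remark on the chemistry: the target has no stereogenic element, so the SMILES defines it fully. Ring A is the dibromo ring and ring B the tribromo ring. Each ring is numbered from its CH2-bearing carbon (C1), which places the hydroxyls on C3 and C4.

Numbering used throughout: 1 3,4-dihydroxybenzaldehyde; 2 methanesulfonyl chloride; 3 ring A aldehyde mono-mesylate; 4 tert-butyldimethylsilyl chloride; 5 silylated ring A aldehyde; 6 ring A benzylic alcohol; 7 bis-silylated ring B aldehyde; 8 ring B benzylic alcohol; 9 trichloroacetonitrile; 10 ring B trichloroacetimidate; 11 tris-silylated dibenzyl ether; 12 bromine-free dibenzyl ether with O4 of ring A mesylated; 13 bromine; 14 pentabromo mesylate; 15 target.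

## Analysis of the target

- Target 15 (C14H9Br5O5) is an unsymmetrical dibenzyl ether: two benzene rings joined by a CH2–O–CH2 chain, with no further ring and no stereocenter.
- Both rings are 3,4-dihydroxybenzyl units. Ring A carries bromine on C2 and C6 and keeps a hydrogen on C5; ring B carries bromine on C2, C5 and C6 and is fully substituted.
- The sensitive groups are the two catechols, which are oxidised to o-quinones by air in base and by halogen oxidants, and the two benzylic C–O bonds. Each of these is para to a phenolic oxygen (O4) and therefore ionises easily under acid through a quinone-methide-like cation.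
- There is no skeletal problem. The difficulty is regiochemical: five bromines must be placed and the sixth open position, C5 of ring A, must stay C–H, and the two rings differ only in that one position.
- The feature the plan rests on is that every bromine is ortho or para to a phenolic oxygen. C2 and C6 are ortho and para to O3, and C5 is ortho to O4 and to nothing else.
- The halogen pattern of a ring is therefore decided by which oxygens may activate it: O3 alone gives the ring A pattern, O3 together with O4 gives the ring B pattern.
- One deactivating group on O4 of ring A should thus translate into the whole substitution pattern in one bromination. This mirrors a biosynthesis in which electrophilic bromine is delivered to a preformed phenol.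

## Retrosynthetic reasoning

15 from 14. The last operation only unmasks O4 of ring A by cutting its S–O bond. A sulfonate is chosen as the mask because it withdraws the oxygen lone pairs, does not move between the two neighbouring oxygens as an acyl group would, and survives bromine and acid. The forward step must cleave it with base without oxidising the catechols or breaking the ether.

14 from 12 and 13. All five C–Br bonds are cut at once. This is the point of the plan: in 12 the free O3 and O4 of ring B activate C2, C5 and C6, while in ring A only O3 is free and activates C2 and C6, so C5 of ring A has no activating oxygen. Cutting the C–Br bonds last means no brominated building block has to be made or differentiated, and the two rings can be built from the same aldehyde. The forward reaction must deliver five electrophilic brominations without ipso attack at C1 of ring B, without oxidation of the catechol and without acid cleavage of the ether.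

12 from 11. The three free hydroxyls are traced back to silyl ethers. These can be removed by buffered fluoride in an aprotic medium, conditions that touch neither the aryl sulfonate nor the para-hydroxybenzyl ether. Acid-labile or hydrogenolytic groups would endanger the ether link.

11 from 6 and 10. The benzylic C–O bond on the ring B side is cut. That carbon is para to a silyloxy group and gives a stabilised cation, so the ether can be formed under mild acid catalysis from imidate 10 and alcohol 6. The other C–O bond is not chosen because the ring A benzylic carbon gives no stabilised cation, and a base-mediated etherification would expose the aryl mesylate and the aryl silyl ethers to an alkoxide.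

6 from 5, 3, 1 and 2. Functional-group changes only: hydride reduction of aldehyde 5, silylation of the phenol of 3, and sulfonylation of 1 with 2 at its more acidic 4-hydroxyl. This first step fixes the position of the mesylate and therefore the whole later regiochemistry.

10 from 8 and 9, and 8 from 7, 1 and 4. The imidate is the adduct of alcohol 8 with nitrile 9. Alcohol 8 comes from aldehyde 7 by reduction, and 7 from 1 by double silylation with 4.

## Alternatives that were turned down

Alternative 1: Twofold directed C–H oxygenation.
- Disconnection: the C3–O bond of each ring is cut, so that both catechols descend from 4-hydroxyphenyl units. The substrate is A2, the bis(di-tert-butylsilanol) of 2,6-dibromo-4-hydroxybenzyl 2,3,6-tribromo-4-hydroxybenzyl ether.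
- Forward key step: under palladium catalysis with a hypervalent iodine oxidant, each silanol directs palladation of the ortho C3–H by divalent palladium. Oxidation to tetravalent palladium and C–O reductive elimination follow, and the new oxygen closes onto silicon to give the two five-membered dioxasilole rings of A1. Fluoride would then release 15.
- For it: the oxygenation site is unambiguous, since the two ortho C–H bonds of ring A are equivalent by symmetry and ring B has only one. A1 is a robust protected form of both catechols. Neither bromine nor hydroxide ever meets the finished ether, so the final unmasking is milder than in the chosen route.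
- Against it: in A2 four of the five bromines (C2 and C6 of each ring) are meta to the only oxygen of their ring. Phenol-directed bromination cannot produce that pattern, so both halves need long indirect syntheses. The C–H palladation must also succeed twice at positions wedged between a bromine and the silyloxy group of electron-poor polybromoarenes, next to five C–Br bonds and two oxidisable benzylic CH2 groups.
- Comparison: the chosen route lets the oxygens already in place direct every bromine and reaches the pattern in ten steps from one cheap aldehyde. The price is a harsher last deprotection.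

Alternative 2: Ring B by cycloaddition of a thiophene dioxide.
- Disconnection: ring B is taken apart at C1–C2 and C5–C6 into A4, 2,5-dibromo-3,4-bis(methoxymethoxy)thiophene 1,1-dioxide, and A5, the 3-bromoprop-2-ynyl ether of 2,6-dibromo-3,4-bis(methoxymethoxy)benzyl alcohol.
- Forward key step: a thermal [4+2] cycloaddition of A4 across the triple bond of A5, followed by cheletropic loss of the sulfonyl bridge, gives the hexasubstituted ring B of A3, the tetrakis(methoxymethyl) ether of the target.
- For it: the substitution pattern of ring B is fixed by construction, the diene is symmetrical so there is no regiochemical question, and ipso attack is impossible. On certainty of the ring B pattern it is stronger than the chosen route.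
- Against it: an electron-rich 3,4-dialkoxythiophene is hard to oxidise to its dioxide, and such dioxides tend to dimerise. The dioxide is an electron-poor diene and a bromoalkyne is a poor partner for it, so the acetals and the bromoalkyne must survive strong heating. A5 still needs regiocontrolled dibromination of ring A at C2 and C6 but not C5, which is the same O3/O4 differentiation the chosen plan uses. The four acetals must finally be removed with acid, the condition under which the para-oxygenated benzylic ether ionises.
- Comparison: the step count is clearly higher. The chosen strategy offers one operation for all five halogens and no acid at the end.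

Alternative 3: Ring A by cycloaddition of a dibromopyrone.
- Disconnection: ring A is taken apart at C2–C3 and C4–C5 into A7, a 3,5-dibromo-2-pyrone carrying the ring B benzyloxymethyl group on C4, and the alkyne A8, di-tert-butoxyethyne.
- Forward key step: an inverse-demand [4+2] addition of A8 across C3 and C6 of A7 and decarboxylative aromatisation give A6, the target with ring A as its di-tert-butyl ether and ring B as its bis(methoxymethyl) ether.
- For it: the C5–H of ring A is placed by construction, since it is the C6–H of the pyrone. The alkyne is symmetrical, and 3,5-dibromo-2-pyrones are known to react as dienes with electron-rich partners. On placing that one hydrogen it is more certain than a selectivity argument.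
- Against it: A8 is thermally fragile and loses isobutene on moderate heating, while the cycloaddition and decarboxylation need heat. A7 needs its own multistep synthesis, and the ring B it carries must still be tribrominated conventionally. tert-Butyl ethers and acetals again call for acid at the end.
- Comparison: two fragment syntheses plus a delicate cycloaddition against ten ordinary steps. The chosen strategy instead secures the C5–H by a single sulfonate and offers a much shorter sequence.

Key step: step 9

## Route

Step 1
Reactants: 1 3,4-dihydroxybenzaldehyde; 2 methanesulfonyl chloride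
Product: 3 4-formyl-2-hydroxyphenyl methanesulfonate (3-hydroxy-4-mesyloxybenzaldehyde)
Conditions: MsCl (1.0 equiv), Et3N (1.05 equiv), THF, −20 °C to 0 °C
Reagents that add atoms: methanesulfonyl chloride, CS(=O)(=O)Cl
Why: The 4-hydroxyl is para to the formyl group and markedly more acidic than the 3-hydroxyl, so one equivalent of amine base forms only the 4-phenoxide, which is O-sulfonylated (regioselective sulfonylation of a phenol, the same acidity control as in selective 4-O-alkylation of this aldehyde); the regiochemistry should be confirmed on 3 before going on.

Step 2
Reactants: 3 4-formyl-2-hydroxyphenyl methanesulfonate; 4 tert-butyldimethylsilyl chloride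
Product: 5 2-[(tert-butyldimethylsilyl)oxy]-4-formylphenyl methanesulfonate
Conditions: TBSCl (1.2 equiv), imidazole (2.5 equiv), CH2Cl2, 0 °C to rt
Reagents that add atoms: tert-butyldimethylsilyl chloride, CC(C)(C)[Si](C)(C)Cl
Why: Standard imidazole-promoted silylation of a phenol; the near-neutral medium leaves the neighbouring aryl mesylate untouched and gives O3 a cap that fluoride removes later.

Step 3
Reactants: 5 2-[(tert-butyldimethylsilyl)oxy]-4-formylphenyl methanesulfonate
Product: 6 2-[(tert-butyldimethylsilyl)oxy]-4-(hydroxymethyl)phenyl methanesulfonate
Conditions: NaBH4 (0.6 equiv), THF/MeOH 4:1, −10 °C, short reaction time; sat. aq. NH4Cl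
Reagents that add atoms: none
Why: Chemoselective borohydride reduction of an aromatic aldehyde; the aryl sulfonate and the aryl silyl ether should be inert at low temperature when the reaction is kept short and quenched with a mild acid.

Step 4
Reactants: 1 3,4-dihydroxybenzaldehyde; 4 tert-butyldimethylsilyl chloride
Product: 7 3,4-bis[(tert-butyldimethylsilyl)oxy]benzaldehyde
Conditions: TBSCl (2.3 equiv), imidazole (5 equiv), DMF, rt
Reagents that add atoms: tert-butyldimethylsilyl chloride, CC(C)(C)[Si](C)(C)Cl
Why: Exhaustive silylation of a catechol under standard imidazole conditions.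

Step 5
Reactants: 7 3,4-bis[(tert-butyldimethylsilyl)oxy]benzaldehyde
Product: 8 {3,4-bis[(tert-butyldimethylsilyl)oxy]phenyl}methanol
Conditions: NaBH4 (0.6 equiv), THF/MeOH 4:1, 0 °C; sat. aq. NH4Cl
Reagents that add atoms: none
Why: Borohydride reduction of an aromatic aldehyde in the presence of aryl silyl ethers, which tolerate these conditions.

Step 6
Reactants: 8 {3,4-bis[(tert-butyldimethylsilyl)oxy]phenyl}methanol; 9 trichloroacetonitrile
Product: 10 3,4-bis[(tert-butyldimethylsilyl)oxy]benzyl 2,2,2-trichloroacetimidate
Conditions: Cl3CCN (2 equiv), DBU (0.1 equiv), CH2Cl2, 0 °C; quick filtration through Et3N-deactivated silica, used at once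
Reagents that add atoms: trichloroacetonitrile, N#CC(Cl)(Cl)Cl
Why: Base-catalysed addition of the alcohol to the nitrile (trichloroacetimidate formation), the activation used for para-methoxybenzyl alcohol; 10 is used directly because electron-rich benzylic imidates rearrange on storage.

Step 7
Reactants: 6 2-[(tert-butyldimethylsilyl)oxy]-4-(hydroxymethyl)phenyl methanesulfonate; 10 3,4-bis[(tert-butyldimethylsilyl)oxy]benzyl 2,2,2-trichloroacetimidate
Product: 11 4-({[3,4-bis(tert-butyldimethylsilyloxy)phenyl]methoxy}methyl)-2-[(tert-butyldimethylsilyl)oxy]phenyl methanesulfonate
Conditions: 10 (1.4 equiv), camphorsulfonic acid (0.1 equiv), 4 Å molecular sieves, CH2Cl2, 0 °C to rt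
Reagents that add atoms: none
Why: Acid-catalysed benzylation of a primary alcohol by a trichloroacetimidate: protonation at nitrogen releases trichloroacetamide and a benzylic cation stabilised by the para-silyloxy group, which the hydroxyl of 6 captures; no strong base meets the mesylate or the aryl silyl ethers.

Step 8
Reactants: 11 4-({[3,4-bis(tert-butyldimethylsilyloxy)phenyl]methoxy}methyl)-2-[(tert-butyldimethylsilyl)oxy]phenyl methanesulfonate
Product: 12 4-{[(3,4-dihydroxyphenyl)methoxy]methyl}-2-hydroxyphenyl methanesulfonate (3,4-dihydroxybenzyl 3-hydroxy-4-mesyloxybenzyl ether)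
Conditions: TBAF (3.3 equiv), AcOH (3.5 equiv), THF, 0 °C; pH 5 to 6 buffer work-up, no alcohol solvents
Reagents that add atoms: none
Why: Fluoride cleavage of three aryl silyl ethers; the acetic acid buffer keeps the freed oxygens protonated, so no phenoxide can attack the sulfonate or expel the benzylic ether, and the aprotic medium avoids solvolysis of the para-hydroxybenzyl ether.

Step 9
Reactants: 12 4-{[(3,4-dihydroxyphenyl)methoxy]methyl}-2-hydroxyphenyl methanesulfonate; 13 bromine
Product: 14 3,5-dibromo-2-hydroxy-4-{[(2,3,6-tribromo-4,5-dihydroxyphenyl)methoxy]methyl}phenyl methanesulfonate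
Conditions: Br2 (5.1 equiv, slow addition as a CH2Cl2 solution), NaOAc (7 equiv), CH2Cl2/AcOH 4:1, −20 °C to 0 °C (rt for the last substitutions if needed), dark; aq. Na2S2O4 quench
Reagents that add atoms: bromine, BrBr
Why: Each C–Br bond forms by ordinary electrophilic aromatic substitution: bromine attacks a position ortho or para to a free phenolic oxygen, the arenium ion is stabilised by that oxygen and loses its proton to acetate. The closest known reactions are the exhaustive bromination of 4-alkylcatechols to their tribromides and the ortho/para dibromination of 3-hydroxy-4-O-substituted benzyl and benzaldehyde systems; here both run on one molecule. No ring is closed and no stereocenter is formed. The selectivity needed is fivefold substitution with C5 of ring A left as C–H: in ring B the free O3 and O4 together activate C2, C5 and C6, whereas in ring A only O3 is free and activates C2 and C6, while C5 is meta to O3 and ortho only to the sulfonylated O4, whose lone pairs are drawn into the sulfonyl group. The mesylate should not shift to O3, since that would need an endocyclic displacement at sulfur through a five-membered transition state and no phenoxide exists in the acidic buffer. The second requirement is survival of the CH2–O–CH2 link: acetate turns HBr into NaBr and AcOH so that the para-hydroxybenzyl C–O bond of ring B is not ionised, and slow addition in the cold keeps the bromine concentration low while the unbrominated catechol, the most oxidisable and most ipso-prone species, is consumed. The first bromine should enter ring B at C6, para to O3 and next to C1, which shields the ipso position, and the reductive quench returns any o-quinone to the catechol.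

Step 10
Reactants: 14 3,5-dibromo-2-hydroxy-4-{[(2,3,6-tribromo-4,5-dihydroxyphenyl)methoxy]methyl}phenyl methanesulfonate
Product: 15 3,5-dibromo-4-{[(2,3,6-tribromo-4,5-dihydroxyphenyl)methoxy]methyl}benzene-1,2-diol (target)
Conditions: NaOH (2 M aq., 8 equiv), Na2S2O4 (0.5 equiv), degassed THF/H2O, Ar, 0 °C to rt (40 °C only if slow); then cold 1 M HCl to pH 3, EtOAc extraction
Reagents that add atoms: none
Why: Alkaline hydrolysis of an aryl methanesulfonate (hydroxide attack at sulfur or E1cB loss of sulfene, with the dibromocatecholate as leaving group); oxygen is excluded and dithionite is present because catecholates autoxidise, and cold acidification to about pH 3 avoids acid-promoted ionisation of the benzylic ether.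

## Compound list

1 | 3,4-dihydroxybenzaldehyde | O=Cc1ccc(O)c(O)c1 | starting material
2 | methanesulfonyl chloride | CS(=O)(=O)Cl | starting material
3 | 4-formyl-2-hydroxyphenyl methanesulfonate | CS(=O)(=O)Oc1ccc(C=O)cc1O | intermediate
4 | tert-butyldimethylsilyl chloride | CC(C)(C)[Si](C)(C)Cl | starting material
5 | 2-[(tert-butyldimethylsilyl)oxy]-4-formylphenyl methanesulfonate | CS(=O)(=O)Oc1ccc(C=O)cc1O[Si](C)(C)C(C)(C)C | intermediate
6 | 2-[(tert-butyldimethylsilyl)oxy]-4-(hydroxymethyl)phenyl methanesulfonate | CS(=O)(=O)Oc1ccc(CO)cc1O[Si](C)(C)C(C)(C)C | intermediate
7 | 3,4-bis[(tert-butyldimethylsilyl)oxy]benzaldehyde | O=Cc1ccc(O[Si](C)(C)C(C)(C)C)c(O[Si](C)(C)C(C)(C)C)c1 | intermediate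
8 | {3,4-bis[(tert-butyldimethylsilyl)oxy]phenyl}methanol | OCc1ccc(O[Si](C)(C)C(C)(C)C)c(O[Si](C)(C)C(C)(C)C)c1 | intermediate
9 | trichloroacetonitrile | N#CC(Cl)(Cl)Cl | starting material
10 | 3,4-bis[(tert-butyldimethylsilyl)oxy]benzyl 2,2,2-trichloroacetimidate | N=C(OCc1ccc(O[Si](C)(C)C(C)(C)C)c(O[Si](C)(C)C(C)(C)C)c1)C(Cl)(Cl)Cl | intermediate
11 | 4-({[3,4-bis(tert-butyldimethylsilyloxy)phenyl]methoxy}methyl)-2-[(tert-butyldimethylsilyl)oxy]phenyl methanesulfonate | CS(=O)(=O)Oc1ccc(COCc2ccc(O[Si](C)(C)C(C)(C)C)c(O[Si](C)(C)C(C)(C)C)c2)cc1O[Si](C)(C)C(C)(C)C | intermediate
12 | 4-{[(3,4-dihydroxyphenyl)methoxy]methyl}-2-hydroxyphenyl methanesulfonate | CS(=O)(=O)Oc1ccc(COCc2ccc(O)c(O)c2)cc1O | intermediate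
13 | bromine | BrBr | starting material
14 | 3,5-dibromo-2-hydroxy-4-{[(2,3,6-tribromo-4,5-dihydroxyphenyl)methoxy]methyl}phenyl methanesulfonate | CS(=O)(=O)Oc1cc(Br)c(COCc2c(Br)c(O)c(O)c(Br)c2Br)c(Br)c1O | intermediate
15 | 3,5-dibromo-4-{[(2,3,6-tribromo-4,5-dihydroxyphenyl)methoxy]methyl}benzene-1,2-diol | Oc1cc(Br)c(COCc2c(Br)c(O)c(O)c(Br)c2Br)c(Br)c1O | target

## Step count and least certain steps

Total step count: 10. Longest linear sequence: 7 steps (steps 1, 2, 3, 7, 8, 9, 10; the ring B branch through steps 4, 5, 6 is equally long).

Step 9 (key step).
- What may go wrong: ipso attack of bromine at C1 of ring B, which is para to the free O4, with loss of the side chain. Oxidation of the still unbrominated catechol to an o-quinone that tautomerises to a quinone methide. Acid-mediated ionisation of the ring B benzylic C–O bond. Stalling before the hindered C2 positions are filled.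
- Fallback: a staged bromination in which ring B is brominated while C1 still carries a formyl group, which can neither be expelled nor ionise. It sets out from 1 and 6 and comes back at 14. Compound 1 is brominated exhaustively (excess Br2, AcOH, catalytic iron powder, warm) to 2,3,6-tribromo-4,5-dihydroxybenzaldehyde F1. This is silylated (TBSCl, imidazole, DMF) to 2,3,6-tribromo-4,5-bis[(tert-butyldimethylsilyl)oxy]benzaldehyde F2 and reduced with NaBH4 to {2,3,6-tribromo-4,5-bis[(tert-butyldimethylsilyl)oxy]phenyl}methanol F3. In parallel 6 is converted with 9 and catalytic DBU into 3-[(tert-butyldimethylsilyl)oxy]-4-(mesyloxy)benzyl 2,2,2-trichloroacetimidate F4. F3 and F4 are joined under catalytic TfOH in CH2Cl2 to the tris-silylated tribromo dibenzyl ether F5. Buffered TBAF/AcOH gives 2-hydroxy-4-{[(2,3,6-tribromo-4,5-dihydroxyphenyl)methoxy]methyl}phenyl methanesulfonate F6, in which ring B is already complete. Two equivalents of 13 with NaOAc then brominate only C2 and C6 of ring A and give 14.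

Step 10.
- What may go wrong: cleavage of the dibenzyl ether by expulsion of the benzylic alkoxide from an O4 phenoxide (quinone methide formation) if warming is needed. Autoxidation of the catecholates. Sluggish S–O cleavage, because the leaving group is a doubly charged catecholate.
- Fallback: a protect–eliminate–deprotect sequence in anhydrous medium, from 14 back to 15. The three phenols of 14 are silylated (TBSCl, imidazole, DMF) to the tris(tert-butyldimethylsilyl) ether of 14, F7. LDA in THF at −78 °C deprotonates the methyl group of the mesylate and expels sulfene, giving the tris-silylated pentabromo phenol F8 after a mild acidic quench. Any silyl shift between the two neighbouring oxygens of ring A is without consequence. TBAF/AcOH in THF at 0 °C then removes all silyl groups and gives 15.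

Step 1.
- What may go wrong: incomplete regiocontrol, that is sulfonylation at O3 or at both oxygens. This would place the deactivating group on the wrong oxygen and invert the bromination pattern of ring A.
- Fallback: fix the regiochemistry by the starting material. It sets out from 2 and commercial vanillin F9 and comes back at 3. Vanillin F9 is mesylated (MsCl, Et3N, CH2Cl2, 0 °C) to 4-formyl-2-methoxyphenyl methanesulfonate F10. The methyl ether is then cleaved with BBr3 (CH2Cl2, −78 °C to 0 °C, limited excess and time to spare the aldehyde), which leaves the aryl sulfonate and gives 3.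

Step 7.
- What may go wrong: Friedel–Crafts self-alkylation and oligomerisation of the electron-rich ring B cation, rearrangement of the imidate to the N-benzyl amide, or acid-induced loss of an aryl silyl group.
- Fallback: reverse the polarity so that no stabilised ring B cation is formed. It sets out from 6 and 8 and comes back at 11. Compound 6 is converted with CBr4 and PPh3 (CH2Cl2, 0 °C) into 4-(bromomethyl)-2-[(tert-butyldimethylsilyl)oxy]phenyl methanesulfonate F11. This unactivated benzylic bromide alkylates alcohol 8 under neutral conditions with Ag2O (CH2Cl2, 4 Å molecular sieves, rt, dark) to give 11.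

## Further compounds

F1 | step 9 | 2,3,6-tribromo-4,5-dihydroxybenzaldehyde | O=Cc1c(Br)c(O)c(O)c(Br)c1Br
F2 | step 9 | 2,3,6-tribromo-4,5-bis[(tert-butyldimethylsilyl)oxy]benzaldehyde | O=Cc1c(Br)c(O[Si](C)(C)C(C)(C)C)c(O[Si](C)(C)C(C)(C)C)c(Br)c1Br
F3 | step 9 | {2,3,6-tribromo-4,5-bis[(tert-butyldimethylsilyl)oxy]phenyl}methanol | OCc1c(Br)c(O[Si](C)(C)C(C)(C)C)c(O[Si](C)(C)C(C)(C)C)c(Br)c1Br
F4 | step 9 | 3-[(tert-butyldimethylsilyl)oxy]-4-(mesyloxy)benzyl 2,2,2-trichloroacetimidate | CS(=O)(=O)Oc1ccc(COC(=N)C(Cl)(Cl)Cl)cc1O[Si](C)(C)C(C)(C)C
F5 | step 9 | 2-[(tert-butyldimethylsilyl)oxy]-4-({[2,3,6-tribromo-4,5-bis(tert-butyldimethylsilyloxy)phenyl]methoxy}methyl)phenyl methanesulfonate | CS(=O)(=O)Oc1ccc(COCc2c(Br)c(O[Si](C)(C)C(C)(C)C)c(O[Si](C)(C)C(C)(C)C)c(Br)c2Br)cc1O[Si](C)(C)C(C)(C)C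
F6 | step 9 | 2-hydroxy-4-{[(2,3,6-tribromo-4,5-dihydroxyphenyl)methoxy]methyl}phenyl methanesulfonate | CS(=O)(=O)Oc1ccc(COCc2c(Br)c(O)c(O)c(Br)c2Br)cc1O
F7 | step 10 | 3,5-dibromo-2-[(tert-butyldimethylsilyl)oxy]-4-({[2,3,6-tribromo-4,5-bis(tert-butyldimethylsilyloxy)phenyl]methoxy}methyl)phenyl methanesulfonate | CS(=O)(=O)Oc1cc(Br)c(COCc2c(Br)c(O[Si](C)(C)C(C)(C)C)c(O[Si](C)(C)C(C)(C)C)c(Br)c2Br)c(Br)c1O[Si](C)(C)C(C)(C)C
F8 | step 10 | 3,5-dibromo-2-[(tert-butyldimethylsilyl)oxy]-4-({[2,3,6-tribromo-4,5-bis(tert-butyldimethylsilyloxy)phenyl]methoxy}methyl)phenol | Oc1cc(Br)c(COCc2c(Br)c(O[Si](C)(C)C(C)(C)C)c(O[Si](C)(C)C(C)(C)C)c(Br)c2Br)c(Br)c1O[Si](C)(C)C(C)(C)C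
F9 | step 1 | vanillin (4-hydroxy-3-methoxybenzaldehyde) | COc1cc(C=O)ccc1O
F10 | step 1 | 4-formyl-2-methoxyphenyl methanesulfonate | COc1cc(C=O)ccc1OS(C)(=O)=O
F11 | step 7 | 4-(bromomethyl)-2-[(tert-butyldimethylsilyl)oxy]phenyl methanesulfonate | CS(=O)(=O)Oc1ccc(CBr)cc1O[Si](C)(C)C(C)(C)C
A1 | alternative 1 | bis(di-tert-butylsilylene) derivative of the target | CC(C)(C)[Si]1(Oc2cc(Br)c(COCc3c(Br)c4O[Si](C(C)(C)C)(C(C)(C)C)Oc4c(Br)c3Br)c(Br)c2O1)C(C)(C)C
A2 | alternative 1 | bis(di-tert-butylhydroxysilyl) ether of 2,6-dibromo-4-hydroxybenzyl 2,3,6-tribromo-4-hydroxybenzyl ether | CC(C)(C)[Si](O)(Oc1cc(Br)c(COCc2c(Br)cc(O[Si](O)(C(C)(C)C)C(C)(C)C)c(Br)c2Br)c(Br)c1)C(C)(C)C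
A3 | alternative 2 | tetrakis(methoxymethyl) ether of the target | COCOc1cc(Br)c(COCc2c(Br)c(OCOC)c(OCOC)c(Br)c2Br)c(Br)c1OCOC
A4 | alternative 2 | 2,5-dibromo-3,4-bis(methoxymethoxy)thiophene 1,1-dioxide | COCOC1=C(Br)S(=O)(=O)C(Br)=C1OCOC
A5 | alternative 2 | 2,6-dibromo-3,4-bis(methoxymethoxy)benzyl 3-bromoprop-2-yn-1-yl ether | BrC#CCOCc1c(Br)c(OCOC)c(OCOC)cc1Br
A6 | alternative 3 | target with ring A as di-tert-butyl ether and ring B as bis(methoxymethyl) ether | CC(C)(C)Oc1cc(Br)c(COCc2c(Br)c(OCOC)c(OCOC)c(Br)c2Br)c(Br)c1OC(C)(C)C
A7 | alternative 3 | 3,5-dibromo-4-({[2,3,6-tribromo-4,5-bis(methoxymethoxy)phenyl]methoxy}methyl)-2H-pyran-2-one | O=C1OC=C(Br)C(COCc2c(Br)c(OCOC)c(OCOC)c(Br)c2Br)=C1Br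
A8 | alternative 3 | di-tert-butoxyethyne | CC(C)(C)OC#COC(C)(C)C
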